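**Retrosynthetic overview**

1. The target is read as methyl (13E)-19-acetoxylabda-8,13-dien-15-oate, (4S,5R,10S). Labdane numbering is used throughout: ring A = C1–C5/C10, ring B = C5–C10, C17 on C8, C18 (methyl) and C19 (CH2OAc) on C4, C20 on C10, side chain C11–C16 on C9.
2. Late disconnections: the O-acetyl group; C13=C14 (Horner–Wadsworth–Emmons reaction on a C13 methyl ketone); C11=C12 (olefination of a C11 aldehyde, then saturation); C4–C18 (ester enolate methylation after one ester of a C4 geminal diester is removed).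
3. Key disconnection: ring B is opened as a Diels–Alder adduct by cutting C8–C9 and C5–C10 together. This leads to an achiral open-chain trienal (C5=C6–C7=C8 diene, C9=C10 enal with C11 as CHO, C1–C4 as tether), so rings A and B form in the same step, ring A as the tether ring and ring B as the cycloadduct ring.
4. Enabling feature: in the six-membered ring B the bond C8–C9 lies opposite the ring-fusion bond C5–C10, C10 carries a methyl group and C9 carries C11. C20–C10=C9–C11 is therefore the (E)-3-methylalk-2-enal end of a geranyl unit, and the ring A atoms C1–C4 are a four-atom tether. The adduct has its alkene at C6=C7 and sp3 centres at C8/C9; the C8=C9 double bond is restored through the C11 aldehyde (hydrogenation, then selenoxide elimination).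
5. The trienal is assembled from geranyl acetate (C1–C3, C9–C11, C20) and a pentenylidene malonate (C4–C8, C17, C19), joined at C3–C4.

Key step: step 8

Assumption: the enantiomer of the oxazaborolidinium catalyst is taken to be the one that leaves open the enal face leading to 13.

**Route**

Step 1
Reactants: 1 geranyl acetate [(2E)-3,7-dimethylocta-2,6-dien-1-yl acetate]
Product: 3 (2E)-3-methyl-6-oxohex-2-en-1-yl acetate, via secondary ozonide 2 (not isolated)
Conditions: O3 (1.0 equiv), CH2Cl2, −78 °C; then Me2S, −78 °C → rt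
Reagents that add atoms: ozone, [O-][O+]=O
Why: Ozone should attack the electron-rich terminal trisubstituted alkene much faster than the alkene deactivated by the allylic acetate, so one equivalent cleaves only the isopropylidene end (ozonolysis with reductive work-up).

Step 2
Reactants: 3 (2E)-3-methyl-6-oxohex-2-en-1-yl acetate
Product: 4 (2E)-6-hydroxy-3-methylhex-2-en-1-yl acetate
Conditions: NaBH4, MeOH, 0 °C
Reagents that add atoms: none
Why: Chemoselective hydride reduction of the aldehyde at 0 °C should leave the acetate and the alkene untouched.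

Step 3
Reactants: 4 (2E)-6-hydroxy-3-methylhex-2-en-1-yl acetate
Product: 5 (2E)-6-iodo-3-methylhex-2-en-1-yl acetate
Conditions: I2, PPh3, imidazole, CH2Cl2, 0 °C → rt
Reagents that add atoms: iodine, II
Why: Appel-type iodination of the primary alcohol proceeds by SN2 displacement of the oxyphosphonium ion and should not affect the allylic acetate.

Step 4
Reactants: 6 (2E)-pent-2-enal; 7 dimethyl malonate
Product: 8 dimethyl 2-[(2E)-pent-2-en-1-ylidene]propanedioate
Conditions: piperidine (cat.), AcOH (cat.), benzene, reflux, Dean–Stark trap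
Reagents that add atoms: none
Why: Knoevenagel condensation with azeotropic removal of water should give the conjugated dienylidene malonate with the E-alkene of 6 retained.

Step 5
Reactants: 8 dimethyl 2-[(2E)-pent-2-en-1-ylidene]propanedioate; 5 (2E)-6-iodo-3-methylhex-2-en-1-yl acetate
Product: 10 dimethyl 2-[(4E)-6-(acetyloxy)-4-methylhex-4-en-1-yl]-2-[(1E,3E)-penta-1,3-dien-1-yl]propanedioate, via sodium salt 9 (not isolated)
Conditions: NaH, THF/DMF, 0 °C; then 5, 0 °C → rt
Reagents that add atoms: none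
Why: Deprotonation at the ε-CH2 group gives a pentadienyl-type malonate anion that should be alkylated at the malonate carbon by the primary iodide (deconjugative α-alkylation of an alkylidene malonate), which creates the quaternary C4 and the conjugated diene in its more stable E,E geometry.

Step 6
Reactants: 10 dimethyl 2-[(4E)-6-(acetyloxy)-4-methylhex-4-en-1-yl]-2-[(1E,3E)-penta-1,3-dien-1-yl]propanedioate
Product: 11 dimethyl 2-[(4E)-6-hydroxy-4-methylhex-4-en-1-yl]-2-[(1E,3E)-penta-1,3-dien-1-yl]propanedioate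
Conditions: K2CO3 (cat.), MeOH, 0 °C → rt
Reagents that add atoms: none
Why: Base-catalysed transesterification with methanol should remove the allylic acetate while the methyl esters stay unchanged.

Step 7
Reactants: 11 dimethyl 2-[(4E)-6-hydroxy-4-methylhex-4-en-1-yl]-2-[(1E,3E)-penta-1,3-dien-1-yl]propanedioate
Product: 12 dimethyl 2-[(4E)-4-methyl-6-oxohex-4-en-1-yl]-2-[(1E,3E)-penta-1,3-dien-1-yl]propanedioate
Conditions: MnO2 (activated, excess), CH2Cl2, rt
Reagents that add atoms: none
Why: MnO2 oxidises allylic alcohols selectively and should give the (E)-enal without isomerisation or over-oxidation.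

Step 8
Reactants: 12 dimethyl 2-[(4E)-4-methyl-6-oxohex-4-en-1-yl]-2-[(1E,3E)-penta-1,3-dien-1-yl]propanedioate
Product: 13 dimethyl (4aS,5S,6S,8aR)-5-formyl-4a,6-dimethyl-3,4,4a,5,6,8a-hexahydronaphthalene-1,1(2H)-dicarboxylate
Conditions: 3,3-diphenyl-1-(2-methylphenyl)tetrahydro-1H,3H-pyrrolo[1,2-c][1,3,2]oxazaborole (C24H24BNO, 20 mol %, enantiomer chosen for the configuration of 13), HN(SO2CF3)2 (16 mol %), CH2Cl2, −78 → −20 °C
Reagents that add atoms: none
Why: The N-protonated oxazaborolidine binds the formyl oxygen of 12, and the activated s-trans (E)-enal undergoes a concerted but asynchronous intramolecular [4+2] cycloaddition with the (1E,3E)-diene in which the C5–C10 bond is more advanced than the C8–C9 bond that completes ring B. The closest known reaction type is the oxazaborolidinium-catalysed enantioselective intramolecular Diels–Alder reaction of (2E,7E,9E)-deca-2,7,9-trienals to trans-fused octalin carbaldehydes. Ring B closes as the six-membered cycloadduct ring (new bonds C8–C9 and C5–C10, new alkene C6=C7) and ring A closes in the same event as the six-membered tether ring through C5–C10, with the C1–C4 chain in a chair-like arrangement. C5 and C10 are set trans by the endo position of the formyl group (the C20 methyl is cis to the formyl group on the E-dienophile and therefore ends anti to H5), C8 and C9 follow from the E,E-diene and the E-dienophile (C17 methyl, formyl and C20 methyl all cis) and are removed again in step 10, and the absolute sense is set by the catalyst, which leaves only one face of the bound enal open. The step needs endo selectivity and enantiofacial selectivity on an achiral substrate: the first is secured by Lewis-acid activation of the (E)-enal together with the four-atom tether, the second by the chiral pocket, and no stereocentre in the tether competes because C4 carries two identical ester groups, which also favour the folded conformer (Thorpe–Ingold effect). An aldehyde is used as the activating group because in its s-trans complex the C20 methyl faces only the formyl hydrogen.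

Step 9
Reactants: 13 dimethyl (4aS,5S,6S,8aR)-5-formyl-4a,6-dimethyl-3,4,4a,5,6,8a-hexahydronaphthalene-1,1(2H)-dicarboxylate
Product: 14 dimethyl (4aS,5S,6S,8aR)-5-formyl-4a,6-dimethyloctahydronaphthalene-1,1(2H)-dicarboxylate
Conditions: H2 (1 atm), Pd/C (5 wt %), EtOAc, rt
Reagents that add atoms: none
Why: Heterogeneous hydrogenation should saturate the only C=C bond (C6=C7, cis-disubstituted) while the aldehyde and the esters survive.

Step 10
Reactants: 14 dimethyl (4aS,5S,6S,8aR)-5-formyl-4a,6-dimethyloctahydronaphthalene-1,1(2H)-dicarboxylate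
Product: 17 dimethyl (4aS,8aR)-5-formyl-4a,6-dimethyl-3,4,4a,7,8,8a-hexahydronaphthalene-1,1(2H)-dicarboxylate, via selenide 15 (not isolated), via selenoxide 16 (not isolated)
Conditions: PhSeCl, EtOAc, rt; then H2O2 (30 % aq.), pyridine, CH2Cl2, 0 °C → rt
Reagents that add atoms: none
Why: α-Selenenylation of the aldehyde through its enol should place selenium at C9 on the face opposite to the C20 and C17 methyl groups, and the selenoxide then undergoes syn elimination towards the only β-hydrogen (H8, cis to selenium) to give the tetrasubstituted C8=C9 enal.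

Step 11
Reactants: 17 dimethyl (4aS,8aR)-5-formyl-4a,6-dimethyl-3,4,4a,7,8,8a-hexahydronaphthalene-1,1(2H)-dicarboxylate
Product: 18 dimethyl (4aS,8aR)-4a,6-dimethyl-5-[(1E)-3-oxobut-1-en-1-yl]-3,4,4a,7,8,8a-hexahydronaphthalene-1,1(2H)-dicarboxylate
Conditions: NaH, dimethyl (2-oxopropyl)phosphonate, THF, 0 °C → reflux
Reagents that add atoms: dimethyl (2-oxopropyl)phosphonate, COP(=O)(OC)CC(C)=O
Why: Horner–Wadsworth–Emmons olefination with the stabilised β-ketophosphonate anion should convert the hindered enal into the (E)-enone and so attach C12, C13 and C16.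

Step 12
Reactants: 18 dimethyl (4aS,8aR)-4a,6-dimethyl-5-[(1E)-3-oxobut-1-en-1-yl]-3,4,4a,7,8,8a-hexahydronaphthalene-1,1(2H)-dicarboxylate
Product: 19 dimethyl (4aS,8aR)-4a,6-dimethyl-5-(3-oxobutyl)-3,4,4a,7,8,8a-hexahydronaphthalene-1,1(2H)-dicarboxylate
Conditions: H2 (1 atm), Pd/C (5 wt %), EtOAc, rt, stopped after one equivalent of H2
Reagents that add atoms: none
Why: Catalytic hydrogenation should reduce the unhindered disubstituted C11=C12 bond of the dienone and leave the tetrasubstituted C8=C9 bond, as in the conversion of ionones into dihydroionones.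

Step 13
Reactants: 19 dimethyl (4aS,8aR)-4a,6-dimethyl-5-(3-oxobutyl)-3,4,4a,7,8,8a-hexahydronaphthalene-1,1(2H)-dicarboxylate
Product: 20 dimethyl (4aS,8aR)-4a,6-dimethyl-5-[2-(2-methyl-1,3-dioxolan-2-yl)ethyl]-3,4,4a,7,8,8a-hexahydronaphthalene-1,1(2H)-dicarboxylate
Conditions: ethylene glycol, pyridinium p-toluenesulfonate (cat.), benzene, reflux, Dean–Stark trap
Reagents that add atoms: ethylene glycol, OCCO
Why: Acid-catalysed ketalisation with removal of water protects the methyl ketone against the enolate and hydride steps that follow.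

Step 14
Reactants: 20 dimethyl (4aS,8aR)-4a,6-dimethyl-5-[2-(2-methyl-1,3-dioxolan-2-yl)ethyl]-3,4,4a,7,8,8a-hexahydronaphthalene-1,1(2H)-dicarboxylate
Product: 21 methyl (4aS,8aS)-4a,6-dimethyl-5-[2-(2-methyl-1,3-dioxolan-2-yl)ethyl]-1,2,3,4,4a,7,8,8a-octahydronaphthalene-1-carboxylate (both C1 epimers)
Conditions: LiCl, H2O (2 equiv), DMSO, 160 °C
Reagents that add atoms: none
Why: Krapcho dealkoxycarbonylation (chloride attack on an ester methyl group, loss of CO2, protonation) should remove one ester of the geminal diester and leave an enolisable C4–H ester whose configuration is of no consequence.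

Step 15
Reactants: 21 methyl (4aS,8aS)-4a,6-dimethyl-5-[2-(2-methyl-1,3-dioxolan-2-yl)ethyl]-1,2,3,4,4a,7,8,8a-octahydronaphthalene-1-carboxylate
Product: 23 methyl (1S,4aS,8aR)-1,4a,6-trimethyl-5-[2-(2-methyl-1,3-dioxolan-2-yl)ethyl]-1,2,3,4,4a,7,8,8a-octahydronaphthalene-1-carboxylate, via lithium enolate 22 (not isolated)
Conditions: LiN(iPr)2, THF, −78 → 0 °C; then MeI, DMPU, −78 °C → rt
Reagents that add atoms: iodomethane, CI
Why: The exocyclic ester enolate should be methylated from the α face (equatorial attack) because the β face is blocked by the 1,3-diaxial C20 methyl group, which places the new C18 methyl equatorial and the C19 ester axial and so sets C4 (ester enolate alkylation).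

Step 16
Reactants: 23 methyl (1S,4aS,8aR)-1,4a,6-trimethyl-5-[2-(2-methyl-1,3-dioxolan-2-yl)ethyl]-1,2,3,4,4a,7,8,8a-octahydronaphthalene-1-carboxylate
Product: 25 4-[(4aR,5S,8aS)-5-(hydroxymethyl)-2,5,8a-trimethyl-3,4,4a,5,6,7,8,8a-octahydronaphthalen-1-yl]butan-2-one, via hydroxy ketal 24 (not isolated)
Conditions: LiAlH4, THF, 0 °C → reflux; then 1 M HCl, THF, rt
Reagents that add atoms: none
Why: LiAlH4 reduces the hindered axial ester to the primary alcohol, and the acidic work-up should hydrolyse the dioxolane to free the methyl ketone.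

Step 17
Reactants: 25 4-[(4aR,5S,8aS)-5-(hydroxymethyl)-2,5,8a-trimethyl-3,4,4a,5,6,7,8,8a-octahydronaphthalen-1-yl]butan-2-one
Product: 26 methyl (2E)-5-[(4aR,5S,8aS)-5-(hydroxymethyl)-2,5,8a-trimethyl-3,4,4a,5,6,7,8,8a-octahydronaphthalen-1-yl]-3-methylpent-2-enoate
Conditions: NaH, trimethyl phosphonoacetate, THF, 0 °C → reflux
Reagents that add atoms: trimethyl phosphonoacetate, COC(=O)CP(=O)(OC)OC
Why: Horner–Wadsworth–Emmons olefination of the methyl ketone should give the trisubstituted enoate with the E isomer favoured (ester trans to the larger C12 chain), the minor Z isomer being removed by chromatography.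

Step 18
Reactants: 26 methyl (2E)-5-[(4aR,5S,8aS)-5-(hydroxymethyl)-2,5,8a-trimethyl-3,4,4a,5,6,7,8,8a-octahydronaphthalen-1-yl]-3-methylpent-2-enoate
Product: 27 methyl (2E)-5-[(4aR,5S,8aS)-5-(acetoxymethyl)-2,5,8a-trimethyl-3,4,4a,5,6,7,8,8a-octahydronaphthalen-1-yl]-3-methylpent-2-enoate
Conditions: Ac2O, pyridine, 4-(dimethylamino)pyridine (cat.), CH2Cl2, rt
Reagents that add atoms: acetic anhydride, CC(=O)OC(C)=O
Why: Acetylation of the primary neopentyl alcohol under nucleophilic catalysis should complete the target.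

**Compound list**

1 | geranyl acetate, (2E)-3,7-dimethylocta-2,6-dien-1-yl acetate | CC(C)=CCC/C(C)=C/COC(C)=O | starting material
2 | (2E)-5-(5,5-dimethyl-1,2,4-trioxolan-3-yl)-3-methylpent-2-en-1-yl acetate (secondary ozonide) | CC1(C)OOC(CC/C(C)=C/COC(C)=O)O1 | intermediate
3 | (2E)-3-methyl-6-oxohex-2-en-1-yl acetate | O=CCC/C(C)=C/COC(C)=O | intermediate
4 | (2E)-6-hydroxy-3-methylhex-2-en-1-yl acetate | OCCC/C(C)=C/COC(C)=O | intermediate
5 | (2E)-6-iodo-3-methylhex-2-en-1-yl acetate | ICCC/C(C)=C/COC(C)=O | intermediate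
6 | (2E)-pent-2-enal | CC/C=C/C=O | starting material
7 | dimethyl malonate | COC(=O)CC(=O)OC | starting material
8 | dimethyl 2-[(2E)-pent-2-en-1-ylidene]propanedioate | CC/C=C/C=C(C(=O)OC)C(=O)OC | intermediate
9 | sodium salt of 8 (pentadienyl malonate anion) | [Na+].C/C=C/C=C/[C-](C(=O)OC)C(=O)OC | intermediate
10 | dimethyl 2-[(4E)-6-(acetyloxy)-4-methylhex-4-en-1-yl]-2-[(1E,3E)-penta-1,3-dien-1-yl]propanedioate | C/C=C/C=C/C(C(=O)OC)(C(=O)OC)CCC/C(C)=C/COC(C)=O | intermediate
11 | dimethyl 2-[(4E)-6-hydroxy-4-methylhex-4-en-1-yl]-2-[(1E,3E)-penta-1,3-dien-1-yl]propanedioate | C/C=C/C=C/C(C(=O)OC)(C(=O)OC)CCC/C(C)=C/CO | intermediate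
12 | dimethyl 2-[(4E)-4-methyl-6-oxohex-4-en-1-yl]-2-[(1E,3E)-penta-1,3-dien-1-yl]propanedioate | C/C=C/C=C/C(C(=O)OC)(C(=O)OC)CCC/C(C)=C/C=O | intermediate
13 | dimethyl (4aS,5S,6S,8aR)-5-formyl-4a,6-dimethyl-3,4,4a,5,6,8a-hexahydronaphthalene-1,1(2H)-dicarboxylate | O=C[C@H]1[C@@H](C)C=C[C@H]2C(C(=O)OC)(C(=O)OC)CCC[C@]12C | intermediate
14 | dimethyl (4aS,5S,6S,8aR)-5-formyl-4a,6-dimethyloctahydronaphthalene-1,1(2H)-dicarboxylate | O=C[C@H]1[C@@H](C)CC[C@H]2C(C(=O)OC)(C(=O)OC)CCC[C@]12C | intermediate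
15 | dimethyl (4aS,5R,6S,8aS)-5-formyl-4a,6-dimethyl-5-(phenylselanyl)octahydronaphthalene-1,1(2H)-dicarboxylate | O=C[C@@]1([Se]c2ccccc2)[C@@H](C)CC[C@H]3C(C(=O)OC)(C(=O)OC)CCC[C@]13C | intermediate
16 | dimethyl (4aS,5R,6S,8aS)-5-formyl-4a,6-dimethyl-5-(phenylseleninyl)octahydronaphthalene-1,1(2H)-dicarboxylate | O=C[C@@]1([Se](=O)c2ccccc2)[C@@H](C)CC[C@H]3C(C(=O)OC)(C(=O)OC)CCC[C@]13C | intermediate
17 | dimethyl (4aS,8aR)-5-formyl-4a,6-dimethyl-3,4,4a,7,8,8a-hexahydronaphthalene-1,1(2H)-dicarboxylate | O=CC1=C(C)CC[C@H]2C(C(=O)OC)(C(=O)OC)CCC[C@]12C | intermediate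
18 | dimethyl (4aS,8aR)-4a,6-dimethyl-5-[(1E)-3-oxobut-1-en-1-yl]-3,4,4a,7,8,8a-hexahydronaphthalene-1,1(2H)-dicarboxylate | CC(=O)/C=C/C1=C(C)CC[C@H]2C(C(=O)OC)(C(=O)OC)CCC[C@]12C | intermediate
19 | dimethyl (4aS,8aR)-4a,6-dimethyl-5-(3-oxobutyl)-3,4,4a,7,8,8a-hexahydronaphthalene-1,1(2H)-dicarboxylate | CC(=O)CCC1=C(C)CC[C@H]2C(C(=O)OC)(C(=O)OC)CCC[C@]12C | intermediate
20 | dimethyl (4aS,8aR)-4a,6-dimethyl-5-[2-(2-methyl-1,3-dioxolan-2-yl)ethyl]-3,4,4a,7,8,8a-hexahydronaphthalene-1,1(2H)-dicarboxylate | CC1(CCC2=C(C)CC[C@H]3C(C(=O)OC)(C(=O)OC)CCC[C@]23C)OCCO1 | intermediate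
21 | methyl (4aS,8aS)-4a,6-dimethyl-5-[2-(2-methyl-1,3-dioxolan-2-yl)ethyl]-1,2,3,4,4a,7,8,8a-octahydronaphthalene-1-carboxylate (both C1 epimers) | CC1(CCC2=C(C)CC[C@H]3C(C(=O)OC)CCC[C@]23C)OCCO1 | intermediate
22 | lithium ester enolate of 21 | [Li+].CC1(CCC2=C(C)CC[C@H]3C(=C([O-])OC)CCC[C@]23C)OCCO1 | intermediate
23 | methyl (1S,4aS,8aR)-1,4a,6-trimethyl-5-[2-(2-methyl-1,3-dioxolan-2-yl)ethyl]-1,2,3,4,4a,7,8,8a-octahydronaphthalene-1-carboxylate | CC1(CCC2=C(C)CC[C@H]3[C@@](C)(C(=O)OC)CCC[C@]23C)OCCO1 | intermediate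
24 | [(1S,4aS,8aR)-1,4a,6-trimethyl-5-[2-(2-methyl-1,3-dioxolan-2-yl)ethyl]-1,2,3,4,4a,7,8,8a-octahydronaphthalen-1-yl]methanol | CC1(CCC2=C(C)CC[C@H]3[C@@](C)(CO)CCC[C@]23C)OCCO1 | intermediate
25 | 4-[(4aR,5S,8aS)-5-(hydroxymethyl)-2,5,8a-trimethyl-3,4,4a,5,6,7,8,8a-octahydronaphthalen-1-yl]butan-2-one | CC(=O)CCC1=C(C)CC[C@H]2[C@@](C)(CO)CCC[C@]12C | intermediate
26 | methyl (2E)-5-[(4aR,5S,8aS)-5-(hydroxymethyl)-2,5,8a-trimethyl-3,4,4a,5,6,7,8,8a-octahydronaphthalen-1-yl]-3-methylpent-2-enoate | COC(=O)/C=C(\C)CCC1=C(C)CC[C@H]2[C@@](C)(CO)CCC[C@]12C | intermediate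
27 | methyl (2E)-5-[(4aR,5S,8aS)-5-(acetoxymethyl)-2,5,8a-trimethyl-3,4,4a,5,6,7,8,8a-octahydronaphthalen-1-yl]-3-methylpent-2-enoate | COC(=O)/C=C(\C)CCC1=C(C)CC[C@H]2[C@@](C)(COC(C)=O)CCC[C@]12C | target

**Step count and risks**

Total step count: 18. Longest linear sequence: 17 steps (steps 1–3 and 5–18, from geranyl acetate 1); step 4 prepares the second fragment.

The three steps most likely to fail:

Step 8. The β,β-disubstituted enal may cyclise too slowly at low temperature, since the bond C5–C10 joins a carbon next to the quaternary C4 to a carbon that becomes quaternary. The catalyst may also discriminate the two enal faces poorly. The fallback replaces asymmetric catalysis by resolution. It sets out from 12, which is cyclised with an achiral Lewis acid (Me2AlCl, CH2Cl2, −78 → 0 °C) to the racemic endo adduct, that is 13 together with its enantiomer, dimethyl (4aR,5R,6R,8aS)-5-formyl-4a,6-dimethyl-3,4,4a,5,6,8a-hexahydronaphthalene-1,1(2H)-dicarboxylate F1. The mixture is condensed with (1R,2R)-N,N'-dimethyl-1,2-diphenylethane-1,2-diamine (4 Å molecular sieves, Et2O) to the diastereomeric imidazolidines, the aminal of 13 F2 and the aminal of the enantiomer F3, which should be separable by chromatography. Hydrolysis of F2 (dilute aqueous HCl, Et2O) returns to the route at 13.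

Step 10. Selenenylation at the crowded C9, between the quaternary C10 and the methyl-bearing C8, may stall, or the selenoxide may be oxidised further before it eliminates. The fallback uses palladium instead of selenium. It sets out from 14, which is converted with Me3SiOSO2CF3 and Et3N (CH2Cl2, 0 °C) into the trimethylsilyl enol ether of the aldehyde, dimethyl (4aS,6S,8aR)-4a,6-dimethyl-5-{[(trimethylsilyl)oxy]methylidene}octahydronaphthalene-1,1(2H)-dicarboxylate F4. Saegusa–Ito oxidation of F4 (Pd(OAc)2, MeCN, rt), with β-hydride elimination of H8, comes back to the route at 17.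

Step 17. The olefination of the methyl ketone may give poor control of the C13=C14 geometry and a difficult separation of the isomers. The fallback fixes the geometry by a syn carbometalation. It sets out from 25, which is protected as its silyl ether (tBuMe2SiCl, imidazole, DMF), 4-[(4aR,5S,8aS)-5-({[tert-butyl(dimethyl)silyl]oxy}methyl)-2,5,8a-trimethyl-3,4,4a,5,6,7,8,8a-octahydronaphthalen-1-yl]butan-2-one F5. The kinetic enolate (LiN(iPr)2, THF, −78 °C) is trapped with ClP(O)(OEt)2 as the enol diethyl phosphate F6, which is eliminated in the same flask (LiN(iPr)2, −78 °C → rt) to the terminal alkyne, the but-3-yn-1-yl silyl ether F7. Zirconium-catalysed carboalumination (Me3Al, Cp2ZrCl2, CH2Cl2, rt) adds methyl and aluminium syn across the alkyne to give the (E)-alkenyldimethylalane F8. Quenching with ClCO2Me gives the (E)-enoate silyl ether F9, and removal of the silyl group (Bu4NF, THF) comes back to the route at 26.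

**Further compounds**

F1 | step 8 | dimethyl (4aR,5R,6R,8aS)-5-formyl-4a,6-dimethyl-3,4,4a,5,6,8a-hexahydronaphthalene-1,1(2H)-dicarboxylate (enantiomer of 13) | O=C[C@@H]1[C@H](C)C=C[C@@H]2C(C(=O)OC)(C(=O)OC)CCC[C@@]12C
F2 | step 8 | dimethyl (4aS,5S,6S,8aR)-5-[(4R,5R)-1,3-dimethyl-4,5-diphenylimidazolidin-2-yl]-4a,6-dimethyl-3,4,4a,5,6,8a-hexahydronaphthalene-1,1(2H)-dicarboxylate (aminal of 13) | CN1[C@H](c2ccccc2)[C@@H](c3ccccc3)N(C)C1[C@H]4[C@@H](C)C=C[C@H]5C(C(=O)OC)(C(=O)OC)CCC[C@]45C
F3 | step 8 | dimethyl (4aR,5R,6R,8aS)-5-[(4R,5R)-1,3-dimethyl-4,5-diphenylimidazolidin-2-yl]-4a,6-dimethyl-3,4,4a,5,6,8a-hexahydronaphthalene-1,1(2H)-dicarboxylate (aminal of F1) | CN1[C@H](c2ccccc2)[C@@H](c3ccccc3)N(C)C1[C@@H]4[C@H](C)C=C[C@@H]5C(C(=O)OC)(C(=O)OC)CCC[C@@]45C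
F4 | step 10 | dimethyl (4aS,6S,8aR)-4a,6-dimethyl-5-{[(trimethylsilyl)oxy]methylidene}octahydronaphthalene-1,1(2H)-dicarboxylate (enol ether geometry not defined) | C[Si](C)(C)OC=C1[C@@H](C)CC[C@H]2C(C(=O)OC)(C(=O)OC)CCC[C@]12C
F5 | step 17 | 4-[(4aR,5S,8aS)-5-({[tert-butyl(dimethyl)silyl]oxy}methyl)-2,5,8a-trimethyl-3,4,4a,5,6,7,8,8a-octahydronaphthalen-1-yl]butan-2-one | CC(=O)CCC1=C(C)CC[C@H]2[C@@](C)(CO[Si](C)(C)C(C)(C)C)CCC[C@]12C
F6 | step 17 | 4-[(4aR,5S,8aS)-5-({[tert-butyl(dimethyl)silyl]oxy}methyl)-2,5,8a-trimethyl-3,4,4a,5,6,7,8,8a-octahydronaphthalen-1-yl]but-1-en-2-yl diethyl phosphate | C=C(CCC1=C(C)CC[C@H]2[C@@](C)(CO[Si](C)(C)C(C)(C)C)CCC[C@]12C)OP(=O)(OCC)OCC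
F7 | step 17 | tert-butyl{[(1S,4aS,8aR)-5-(but-3-yn-1-yl)-1,4a,6-trimethyl-1,2,3,4,4a,7,8,8a-octahydronaphthalen-1-yl]methoxy}dimethylsilane | C#CCCC1=C(C)CC[C@H]2[C@@](C)(CO[Si](C)(C)C(C)(C)C)CCC[C@]12C
F8 | step 17 | (E)-alkenyldimethylalane from F7 (AlMe2 on C14, new methyl on C13) | C[Al](C)/C=C(\C)CCC1=C(C)CC[C@H]2[C@@](C)(CO[Si](C)(C)C(C)(C)C)CCC[C@]12C
F9 | step 17 | methyl (2E)-5-[(4aR,5S,8aS)-5-({[tert-butyl(dimethyl)silyl]oxy}methyl)-2,5,8a-trimethyl-3,4,4a,5,6,7,8,8a-octahydronaphthalen-1-yl]-3-methylpent-2-enoate | COC(=O)/C=C(\C)CCC1=C(C)CC[C@H]2[C@@](C)(CO[Si](C)(C)C(C)(C)C)CCC[C@]12C
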